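**Plan**

- Feature: in isochromene numbering, ring A is the pyran (O2, C1, C3, C4, C4a, C8a), ring B the carbocycle (C4a, C5, C6, C7, C8, C8a) and ring C the lactone held at C8 through C3'. The fused rings share C4a-C8a; O2-C3=C4-C4a is a latent enone O=C3-C4=C4a, C8a=C1 a latent ethynyl group, and C5-C8 link them, so one enone-alkyne oxa-[4+2] can close rings B and A together.
- Retrosynthetic cuts, in order: C5-Cl and the C4a=C5 unsaturation; C4a-C8a and O2-C1 (nickel-catalysed key step); C4=C4a (cross-metathesis); C5-C6 (allyl addition to a dioxolanone carbonyl); C7-C8 and C3'-C4' (Michael addition then Dieckmann closure).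
- Forward: ring C is made first on the C6-C7-C8 unit, the chain is grown to the dienyl enone, rings B and A close in one step, then dehydrogenation, C5 chlorination and desilylation.
- Stereochemistry: the side-chain centre comes from (S)-2-methylbutan-1-ol, C6' from ethyl (S)-3-hydroxybutanoate, and C7 from (R)-lactic acid through its pivalaldehyde acetal (net retention). C8 is set by substrate-controlled Michael addition of that enolate, C3' by equilibration; all alkenes are E from Wittig-type olefinations and metathesis.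

Key step: step 13

Assumption: C3' lies between two carbonyl groups and is configurationally labile; the drawn (3'R) configuration (C8 and the C6' methyl cis on ring C) is taken to be the one favoured at equilibrium and is reached by tautomerisation in the last step.

**Route**

Step 1
Reactants: 1 (S)-2-methylbutan-1-ol
Product: 3 ethyl (2E,4S)-2,4-dimethylhex-2-enoate, via (S)-2-methylbutanal 2 (not isolated)
Conditions: TEMPO (10 mol%), PhI(OAc)2, CH2Cl2, 23 °C; then Ph3P=C(Me)CO2Et, 23 °C, one pot
Reagents that add atoms: ethyl 2-(triphenylphosphoranylidene)propanoate (CCOC(=O)C(C)=P(c1ccccc1)(c1ccccc1)c1ccccc1)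
Why: The nitroxyl-catalysed oxidation gives the configurationally fragile aldehyde under near-neutral conditions and the stabilised ylide traps it at once in an E-selective Wittig olefination, so the α-stereocentre has no occasion to epimerise.

Step 2
Reactants: 3 ethyl (2E,4S)-2,4-dimethylhex-2-enoate
Product: 4 (2E,4S)-2,4-dimethylhex-2-en-1-ol
Conditions: i-Bu2AlH (2.2 equiv), CH2Cl2, −78 to 0 °C; aqueous potassium sodium tartrate
Reagents that add atoms: none
Why: 1,2-Reduction of an α,β-unsaturated ester to the allylic alcohol with i-Bu2AlH is standard and leaves the trisubstituted alkene and the allylic stereocentre untouched.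

Step 3
Reactants: 4 (2E,4S)-2,4-dimethylhex-2-en-1-ol
Product: 6 (2E,4E,6S)-N-methoxy-N,4,6-trimethylocta-2,4-dienamide, via (2E,4S)-2,4-dimethylhex-2-enal 5 (not isolated)
Conditions: MnO2 (10 equiv), Ph3P=CHC(O)N(OMe)Me, CH2Cl2, reflux
Reagents that add atoms: N-methoxy-N-methyl-2-(triphenylphosphoranylidene)acetamide (CON(C)C(=O)C=P(c1ccccc1)(c1ccccc1)c1ccccc1)
Why: In this tandem oxidation-Wittig reaction MnO2 oxidises only the allylic alcohol and the volatile enal is intercepted in situ by the stabilised amide ylide, which forms the new disubstituted alkene with E geometry.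

Step 4
Reactants: 6 (2E,4E,6S)-N-methoxy-N,4,6-trimethylocta-2,4-dienamide
Product: 7 (4E,6E,8S)-6,8-dimethyldeca-1,4,6-trien-3-one
Conditions: CH2=CHMgBr (1.5 equiv), THF, −78 to 0 °C; inverse quench into cold 1 M HCl
Reagents that add atoms: vinylmagnesium bromide (C=C[Mg]Br)
Why: A Weinreb amide takes up one equivalent of CH2=CHMgBr to a stable chelated tetrahedral adduct, so the ketone appears only on quench, and quenching into acid keeps the released amine protonated so that it cannot add to the vinyl ketone.

Step 5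
Reactants: 8 ethyl (S)-3-hydroxybutanoate
Product: 9 ethyl (3S)-3-{[(diethoxyphosphoryl)acetyl]oxy}butanoate
Conditions: (EtO)2P(O)CH2CO2H, DCC, DMAP (5 mol%), CH2Cl2, 0 to 23 °C
Reagents that add atoms: diethylphosphonoacetic acid (CCOP(=O)(CC(=O)O)OCC)
Why: Carbodiimide (Steglich) esterification acylates the secondary alcohol at oxygen without touching the carbinol carbon, so C6' keeps its S configuration.

Step 6
Reactants: 9 ethyl (3S)-3-{[(diethoxyphosphoryl)acetyl]oxy}butanoate; 10 3-(trimethylsilyl)prop-2-ynal
Product: 11 ethyl (3S)-3-{[(2E)-5-(trimethylsilyl)pent-2-en-4-ynoyl]oxy}butanoate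
Conditions: LiCl, i-Pr2NEt, MeCN, 0 to 23 °C
Reagents that add atoms: none
Why: Horner-Wadsworth-Emmons olefination under LiCl/amine conditions is mild enough for the β-acyloxy ester and the silylalkyne and gives the E-enoate with an unbranched ynal.

Step 7
Reactants: 12 (R)-lactic acid
Product: 13 (2R,5R)-2-tert-butyl-5-methyl-1,3-dioxolan-4-one
Conditions: t-BuCHO, p-TsOH (cat.), H2SO4 (cat.), pentane, reflux with water separator; crystallisation at −78 °C
Reagents that add atoms: pivalaldehyde (CC(C)(C)C=O)
Why: Acid-catalysed acetalisation of the hydroxy acid gives mainly the cis dioxolanone, which crystallises; the new acetal centre (2R) is set under thermodynamic control by the lactate centre and later relays its chirality.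

Step 8
Reactants: 13 (2R,5R)-2-tert-butyl-5-methyl-1,3-dioxolan-4-one; 11 ethyl (3S)-3-{[(2E)-5-(trimethylsilyl)pent-2-en-4-ynoyl]oxy}butanoate
Product: 16 dioxolanone bearing ring C as its 4-hydroxy-5,6-dihydropyran-2-one enol (full name in the list), via lithium enolate of dioxolanone 14 (not isolated), via open-chain Michael adduct enolate 15 (not isolated)
Conditions: LiN(i-Pr)2 (commercial solution), THF, −78 °C; add 11, −78 to −20 °C; AcOH quench
Reagents that add atoms: none
Why: Michael addition of a lithium ester enolate to the enoate is followed on warming by Dieckmann (intramolecular Claisen) closure of the acyl enolate onto the ethyl ester, the known way from 3-acyloxy esters to 4-hydroxy-5,6-dihydropyran-2-ones, with the silyl group blocking 1,6-addition; C7 is set by attack anti to the tert-butyl group (net retention of the lactate configuration, self-regeneration of stereocentres), and C8 by a lithium-bridged synclinal transition state with the acceptor carbonyl next to the enolate oxygen, the C8 hydrogen over the dioxolanone ring and the slim silylalkynyl group outside.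

Step 9
Reactants: 16 dioxolanone bearing ring C
Product: 18 allyl ketone with free C7 hydroxyl and free lactone enol (full name in the list), via magnesium hemiketal 17 (not isolated)
Conditions: allylmagnesium bromide (3 equiv), THF, −78 °C; aqueous NH4Cl at −78 °C, then 23 °C
Reagents that add atoms: allylmagnesium bromide (C=CC[Mg]Br)
Why: At −78 °C a lactone-type carbonyl takes up one allyl unit and the cyclic magnesium hemiketal persists until quench (as in mono-additions to sugar lactones), then loses pivalaldehyde to unveil the α-hydroxy ketone; the first equivalent of reagent converts the acidic lactone enol into its magnesium enolate, which shields ring C.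

Step 10
Reactants: 18 allyl ketone with free C7 hydroxyl and free lactone enol
Product: 20 bis-silylated allyl ketone (full name in the list), via mono-silylated enol ether 19 (not isolated)
Conditions: i-Pr3SiCl (1.1 equiv), imidazole, DMF, 0 °C; then Me3SiCl (2 equiv), 23 °C
Reagents that add atoms: chlorotriisopropylsilane (CC(C)[Si](Cl)(C(C)C)C(C)C); chlorotrimethylsilane (C[Si](C)(C)Cl)
Why: The acidic vinylogous acid is silylated first at oxygen by the bulky chloride, after which the small chlorosilane/imidazole pair caps the hindered tertiary alcohol; no triflate or strong base is present, so the allyl ketone neither enolises nor moves into conjugation.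

Step 11
Reactants: 20 bis-silylated allyl ketone; 7 (4E,6E,8S)-6,8-dimethyldeca-1,4,6-trien-3-one
Product: 21 silylalkynyl dienyl enone (full name in the list)
Conditions: second-generation Hoveyda-Grubbs catalyst RuCl2(H2IMes)(=CH-C6H4-2-O-i-Pr) (10 mol%), 1,4-benzoquinone (20 mol%), 7 (3 equiv), CH2Cl2, 40 °C
Reagents that add atoms: none
Why: Olefin cross-metathesis of a terminal alkene with a vinyl ketone is selective and E-selective, the silyl-capped alkyne and the di- and trisubstituted conjugated alkenes of 7 are poor partners for the ruthenium carbene, and benzoquinone suppresses hydride-induced migration of the β,γ-double bond.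

Step 12
Reactants: 21 silylalkynyl dienyl enone
Product: 22 ethynyl dienyl enone, the cyclisation precursor (full name in the list)
Conditions: AgNO3 (0.2 equiv), 2,6-lutidine, acetone/H2O, 23 °C
Reagents that add atoms: none
Why: Silver-catalysed protiodesilylation acts only on the C(sp)-Si bond through a silver acetylide under buffered neutral conditions, which spare the O-silyl groups and the base-sensitive skipped enedione.

Step 13
Reactants: 22 ethynyl dienyl enone
Product: 23 4a,5-dihydro bicyclic 4H-pyran as a mixture of C4a epimers (full name in the list)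
Conditions: Ni(cod)2 (20 mol%), PMe3 (40 mol%), toluene (0.01 M), 25 to 50 °C
Reagents that add atoms: none
Why: Proposed new method: zerovalent nickel is expected to bind the s-cis enone O=C3-C4=C4a and the tethered ethynyl group and couple them oxidatively, forming the C4a-C8a bond and a seven-membered oxa-nickelacycle held through the enolate oxygen O2 and the former alkyne terminus C1; carbon-oxygen reductive elimination then joins O2 to C1 and returns the zerovalent catalyst. The closest known reaction types are the intermolecular nickel-catalysed [4+2] cycloaddition of enones with alkynes to 4H-pyrans and the nickel-mediated cyclisations of alkynyl enones that end at the nickelacycle; new here is the tethered, ring-fusing version on a terminal alkyne. Ring B closes by 6-exo-dig attack of C4a on C8a, and ring A closes by reductive elimination (O2-C1) from the nickelacycle, giving the six-membered 4H-pyran. The only new stereocentre, C4a, is left uncontrolled because step 14 removes its hydrogen as hydride and both epimers converge. The step needs the C4=C4a enone to react instead of the dienone half of the cross-conjugated ketone, and the alkyne to couple within the molecule instead of oligomerising: the four-atom tether C5-C8 allows only the six-membered closure and forces the terminal alkyne carbon onto oxygen, high dilution and the small donor PMe3 favour the intramolecular path, and the silyl caps at O7 and on the lactone enol remove protic and Michael-donor sites.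

Step 14
Reactants: 23 4a,5-dihydro bicyclic 4H-pyran
Product: 25 pyranylidene ketone (full name in the list), via pyrylium tetrafluoroborate 24 (not isolated)
Conditions: Ph3CBF4 (1.05 equiv), 2,6-di-tert-butylpyridine, CH2Cl2, −40 to 0 °C
Reagents that add atoms: none
Why: The C4a hydrogen of a 4H-pyran is an excellent hydride donor because an aromatic pyrylium ion results, and the hindered pyridine then removes a C5 proton, which is α to the C6 ketone and attached to the γ-position of the pyrylium ring, to give the neutral methylenepyran-type ketone.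

Step 15
Reactants: 25 pyranylidene ketone
Product: 26 5-chloro pyranylidene ketone (full name in the list)
Conditions: N-chlorosuccinimide (1.05 equiv), CH2Cl2, 0 °C, dark
Reagents that add atoms: N-chlorosuccinimide (O=C1CCC(=O)N1Cl)
Why: C5 is the α-carbon of a vinylogous ester fed by O2 through both C3=C4 and C1=C8a and is therefore the most nucleophilic position, so electrophilic chlorination should occur there as in the C5 chlorination of azaphilones, while the hindered, ester-conjugated lactone enol stays silyl-masked.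

Step 16
Reactants: 26 5-chloro pyranylidene ketone
Product: 28 CNP0584120.1, via enol tautomer 27 (not isolated)
Conditions: HF·pyridine, pyridine/THF, 0 to 23 °C; pH 7 buffer
Reagents that add atoms: none
Why: Buffered fluoride cleaves the vinylogous silyl ester and the tertiary trimethylsilyl ether without opening the electrophilic pyran ring, and the liberated enol tautomerises to the 2,4-dione with C3' settling under thermodynamic control.

**Compound list**

1 | (S)-2-methylbutan-1-ol | CC[C@H](C)CO | starting material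
2 | (S)-2-methylbutanal | CC[C@H](C)C=O | intermediate (not isolated)
3 | ethyl (2E,4S)-2,4-dimethylhex-2-enoate | CC[C@H](C)/C=C(C)/C(=O)OCC | intermediate
4 | (2E,4S)-2,4-dimethylhex-2-en-1-ol | CC[C@H](C)/C=C(C)/CO | intermediate
5 | (2E,4S)-2,4-dimethylhex-2-enal | CC[C@H](C)/C=C(C)/C=O | intermediate (not isolated)
6 | (2E,4E,6S)-N-methoxy-N,4,6-trimethylocta-2,4-dienamide | CC[C@H](C)/C=C(C)/C=C/C(=O)N(C)OC | intermediate
7 | (4E,6E,8S)-6,8-dimethyldeca-1,4,6-trien-3-one | CC[C@H](C)/C=C(C)/C=C/C(=O)C=C | intermediate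
8 | ethyl (S)-3-hydroxybutanoate | CCOC(=O)C[C@H](C)O | starting material
9 | ethyl (3S)-3-{[(diethoxyphosphoryl)acetyl]oxy}butanoate | CCOC(=O)C[C@H](C)OC(=O)CP(=O)(OCC)OCC | intermediate
10 | 3-(trimethylsilyl)prop-2-ynal | C[Si](C)(C)C#CC=O | starting material
11 | ethyl (3S)-3-{[(2E)-5-(trimethylsilyl)pent-2-en-4-ynoyl]oxy}butanoate | CCOC(=O)C[C@H](C)OC(=O)/C=C/C#C[Si](C)(C)C | intermediate
12 | (R)-lactic acid | C[C@@H](O)C(=O)O | starting material
13 | (2R,5R)-2-tert-butyl-5-methyl-1,3-dioxolan-4-one | C[C@H]1O[C@@H](C(C)(C)C)OC1=O | intermediate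
14 | lithium enolate of 13 (lithium (2R)-2-tert-butyl-5-methyl-1,3-dioxol-4-olate) | CC1=C([O-])O[C@H](C(C)(C)C)O1.[Li+] | intermediate (not isolated)
15 | lithium ester enolate of the open-chain Michael adduct of 14 and 11 (enolate geometry unassigned) | CCOC(=O)C[C@H](C)OC([O-])=C[C@@H](C#C[Si](C)(C)C)[C@]1(C)O[C@@H](C(C)(C)C)OC1=O.[Li+] | intermediate (not isolated)
16 | (2R,5S)-2-tert-butyl-5-{(1S)-1-[(6S)-4-hydroxy-6-methyl-2-oxo-5,6-dihydro-2H-pyran-3-yl]-3-(trimethylsilyl)prop-2-yn-1-yl}-5-methyl-1,3-dioxolan-4-one | C[C@@]1([C@H](C#C[Si](C)(C)C)C2=C(O)C[C@H](C)OC2=O)O[C@@H](C(C)(C)C)OC1=O | intermediate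
17 | cyclic hemiketal from allyl addition to 16, present as its bromomagnesium alkoxide (hemiketal carbon unassigned; drawn as the free hemiketal) | C=CCC1(O)O[C@H](C(C)(C)C)O[C@@]1(C)[C@H](C#C[Si](C)(C)C)C2=C(O)C[C@H](C)OC2=O | intermediate (not isolated)
18 | (6S)-4-hydroxy-3-[(3S,4S)-4-hydroxy-4-methyl-5-oxo-1-(trimethylsilyl)oct-7-en-1-yn-3-yl]-6-methyl-5,6-dihydro-2H-pyran-2-one | C=CCC(=O)[C@@](C)(O)[C@H](C#C[Si](C)(C)C)C1=C(O)C[C@H](C)OC1=O | intermediate
19 | (6S)-3-[(3S,4S)-4-hydroxy-4-methyl-5-oxo-1-(trimethylsilyl)oct-7-en-1-yn-3-yl]-6-methyl-4-(triisopropylsilyloxy)-5,6-dihydro-2H-pyran-2-one | C=CCC(=O)[C@@](C)(O)[C@H](C#C[Si](C)(C)C)C1=C(O[Si](C(C)C)(C(C)C)C(C)C)C[C@H](C)OC1=O | intermediate (not isolated)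
20 | (6S)-6-methyl-3-[(3S,4S)-4-methyl-5-oxo-1-(trimethylsilyl)-4-(trimethylsilyloxy)oct-7-en-1-yn-3-yl]-4-(triisopropylsilyloxy)-5,6-dihydro-2H-pyran-2-one | C=CCC(=O)[C@@](C)(O[Si](C)(C)C)[C@H](C#C[Si](C)(C)C)C1=C(O[Si](C(C)C)(C(C)C)C(C)C)C[C@H](C)OC1=O | intermediate
21 | (6S)-6-methyl-3-[(3S,4S,7E,10E,12E,14S)-4,12,14-trimethyl-5,9-dioxo-1-(trimethylsilyl)-4-(trimethylsilyloxy)hexadeca-7,10,12-trien-1-yn-3-yl]-4-(triisopropylsilyloxy)-5,6-dihydro-2H-pyran-2-one | CC[C@H](C)/C=C(C)/C=C/C(=O)/C=C/CC(=O)[C@@](C)(O[Si](C)(C)C)[C@H](C#C[Si](C)(C)C)C1=C(O[Si](C(C)C)(C(C)C)C(C)C)C[C@H](C)OC1=O | intermediate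
22 | (6S)-6-methyl-3-[(3R,4S,7E,10E,12E,14S)-4,12,14-trimethyl-5,9-dioxo-4-(trimethylsilyloxy)hexadeca-7,10,12-trien-1-yn-3-yl]-4-(triisopropylsilyloxy)-5,6-dihydro-2H-pyran-2-one | CC[C@H](C)/C=C(C)/C=C/C(=O)/C=C/CC(=O)[C@@](C)(O[Si](C)(C)C)[C@H](C#C)C1=C(O[Si](C(C)C)(C(C)C)C(C)C)C[C@H](C)OC1=O | intermediate (key-step precursor)
23 | (7S,8R)-3-[(1E,3E,5S)-3,5-dimethylhepta-1,3-dien-1-yl]-7-methyl-8-[(6S)-6-methyl-2-oxo-4-(triisopropylsilyloxy)-5,6-dihydro-2H-pyran-3-yl]-7-(trimethylsilyloxy)-4a,5,7,8-tetrahydro-6H-isochromen-6-one (both C4a epimers) | CC[C@H](C)/C=C(C)/C=C/C1=CC2CC(=O)[C@@](C)(O[Si](C)(C)C)[C@@H](C3=C(O[Si](C(C)C)(C(C)C)C(C)C)C[C@H](C)OC3=O)C2=CO1 | intermediate (key-step product)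
24 | (7S,8R)-3-[(1E,3E,5S)-3,5-dimethylhepta-1,3-dien-1-yl]-7-methyl-8-[(6S)-6-methyl-2-oxo-4-(triisopropylsilyloxy)-5,6-dihydro-2H-pyran-3-yl]-6-oxo-7-(trimethylsilyloxy)-5,6,7,8-tetrahydroisochromenylium tetrafluoroborate | CC[C@H](C)/C=C(C)/C=C/c1cc2CC(=O)[C@@](C)(O[Si](C)(C)C)[C@@H](C3=C(O[Si](C(C)C)(C(C)C)C(C)C)C[C@H](C)OC3=O)c2c[o+]1.F[B-](F)(F)F | intermediate (not isolated)
25 | (7S,8R)-3-[(1E,3E,5S)-3,5-dimethylhepta-1,3-dien-1-yl]-7-methyl-8-[(6S)-6-methyl-2-oxo-4-(triisopropylsilyloxy)-5,6-dihydro-2H-pyran-3-yl]-7-(trimethylsilyloxy)-7,8-dihydro-6H-isochromen-6-one | CC[C@H](C)/C=C(C)/C=C/C1=CC2=CC(=O)[C@@](C)(O[Si](C)(C)C)[C@@H](C3=C(O[Si](C(C)C)(C(C)C)C(C)C)C[C@H](C)OC3=O)C2=CO1 | intermediate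
26 | (7S,8R)-5-chloro-3-[(1E,3E,5S)-3,5-dimethylhepta-1,3-dien-1-yl]-7-methyl-8-[(6S)-6-methyl-2-oxo-4-(triisopropylsilyloxy)-5,6-dihydro-2H-pyran-3-yl]-7-(trimethylsilyloxy)-7,8-dihydro-6H-isochromen-6-one | CC[C@H](C)/C=C(C)/C=C/C1=CC2=C(Cl)C(=O)[C@@](C)(O[Si](C)(C)C)[C@@H](C3=C(O[Si](C(C)C)(C(C)C)C(C)C)C[C@H](C)OC3=O)C2=CO1 | intermediate
27 | (7S,8R)-5-chloro-3-[(1E,3E,5S)-3,5-dimethylhepta-1,3-dien-1-yl]-7-hydroxy-8-[(6S)-4-hydroxy-6-methyl-2-oxo-5,6-dihydro-2H-pyran-3-yl]-7-methyl-7,8-dihydro-6H-isochromen-6-one | CC[C@H](C)/C=C(C)/C=C/C1=CC2=C(Cl)C(=O)[C@@](C)(O)[C@@H](C3=C(O)C[C@H](C)OC3=O)C2=CO1 | intermediate (not isolated)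
28 | CNP0584120.1, (7S,8S)-5-chloro-3-[(1E,3E,5S)-3,5-dimethylhepta-1,3-dien-1-yl]-7-hydroxy-7-methyl-8-[(3R,6S)-6-methyl-2,4-dioxooxan-3-yl]-7,8-dihydro-6H-isochromen-6-one | CC[C@H](C)/C=C(C)/C=C/C1=CC2=C(Cl)C(=O)[C@@](C)(O)[C@@H]([C@@H]3C(=O)C[C@H](C)OC3=O)C2=CO1 | target

**Count**

Total: 16 steps. Longest linear sequence: 11 steps (from 8 through steps 5, 6, 8, 9, 10, 11, 12, 13, 14, 15, 16).

**Steps most likely to fail**

Step 13. The nickelacycle may be protonated or lose a β-hydrogen before carbon-oxygen reductive elimination, the terminal alkyne may oligomerise, or the phosphine may isomerise the skipped enedione. The fallback sets out from 22 and rejoins the route at 23, using known reactions only. Anti-Markovnikov hydration of the ethynyl group (CpRu(MeCN)3PF6 with a 2,2'-bipyridine ligand, aqueous acetone) would give the C1 aldehyde F1. An enamine-mediated intramolecular Michael addition (pyrrolidinium acetate cat., CH2Cl2) of C8a to C4a would close ring B (6-exo-trig) to the ring B keto aldehyde F2. Acid-catalysed cyclodehydration of this 1,5-dicarbonyl compound (pyridinium p-toluenesulfonate, toluene, molecular sieves) would close ring A and deliver 23.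

Step 8. The hindered enolate may add too slowly to the singly activated enynoate, so that proton transfer and β-elimination of the acyloxy group intervene, or the higher temperature then needed erodes the face selectivity at C8. The fallback sets out from 8, 10 and 13 and rejoins at 16; it makes ring C first and uses a doubly activated acceptor that reacts at −78 °C. Claisen condensation of 8 with LiCH2CO2t-Bu (THF, −78 to −20 °C) gives tert-butyl (5S)-5-hydroxy-3-oxohexanoate F3. CF3CO2H in CH2Cl2 lactonises it to (6S)-6-methyloxane-2,4-dione F4. Knoevenagel condensation with 10 (piperidinium acetate cat., CH2Cl2, molecular sieves, 0 °C) gives the silylpropynylidene dione F5, which is used at once. Enolate 14 (from 13 and LiN(i-Pr)2) adds to it in conjugate fashion at −78 °C, and acidic quench gives 16.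

Step 11. The ruthenium carbene may be diverted by the internal alkenes of trienone 7, or the allyl ketone may drift into conjugation before the slow coupling with an electron-poor partner takes place. The fallback sets out from 20 and from alcohol 4 and rejoins at 21; the side chain is joined by carbonyl addition instead. Cross-metathesis of 20 with crotonaldehyde (same ruthenium catalyst) gives the skipped keto enal F6. Alcohol 4 is oxidised with MnO2 to enal 5, and Takai olefination (CrCl2, CHI3, THF) turns it into (1E,3E,5S)-1-iodo-3,5-dimethylhepta-1,3-diene F7. Nozaki-Hiyama-Kishi coupling of F7 with F6 (CrCl2, NiCl2 cat., DMF), which is selective for the aldehyde over the C6 ketone, gives the bis-allylic alcohol F8. Dess-Martin periodinane with NaHCO3 oxidises it to 21.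

**Further compounds**

F1 | step 13 | (6S)-6-methyl-3-[(3R,4S,7E,10E,12E,14S)-4,12,14-trimethyl-1,5,9-trioxo-4-(trimethylsilyloxy)hexadeca-7,10,12-trien-3-yl]-4-(triisopropylsilyloxy)-5,6-dihydro-2H-pyran-2-one | CC[C@H](C)/C=C(C)/C=C/C(=O)/C=C/CC(=O)[C@@](C)(O[Si](C)(C)C)[C@H](CC=O)C1=C(O[Si](C(C)C)(C(C)C)C(C)C)C[C@H](C)OC1=O
F2 | step 13 | (2R,3S)-6-[(3E,5E,7S)-5,7-dimethyl-2-oxonona-3,5-dien-1-yl]-3-methyl-2-[(6S)-6-methyl-2-oxo-4-(triisopropylsilyloxy)-5,6-dihydro-2H-pyran-3-yl]-4-oxo-3-(trimethylsilyloxy)cyclohexane-1-carbaldehyde (C1 and C6 of the cyclohexane unassigned) | CC[C@H](C)/C=C(C)/C=C/C(=O)CC1CC(=O)[C@@](C)(O[Si](C)(C)C)[C@@H](C2=C(O[Si](C(C)C)(C(C)C)C(C)C)C[C@H](C)OC2=O)C1C=O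
F3 | step 8 | tert-butyl (5S)-5-hydroxy-3-oxohexanoate | C[C@H](O)CC(=O)CC(=O)OC(C)(C)C
F4 | step 8 | (6S)-6-methyloxane-2,4-dione | C[C@H]1CC(=O)CC(=O)O1
F5 | step 8 | (6S)-6-methyl-3-[3-(trimethylsilyl)prop-2-yn-1-ylidene]oxane-2,4-dione (alkene geometry unassigned) | C[C@H]1CC(=O)C(=CC#C[Si](C)(C)C)C(=O)O1
F6 | step 11 | (6S)-6-methyl-3-[(3S,4S,7E)-4-methyl-5,9-dioxo-1-(trimethylsilyl)-4-(trimethylsilyloxy)non-7-en-1-yn-3-yl]-4-(triisopropylsilyloxy)-5,6-dihydro-2H-pyran-2-one | O=C/C=C/CC(=O)[C@@](C)(O[Si](C)(C)C)[C@H](C#C[Si](C)(C)C)C1=C(O[Si](C(C)C)(C(C)C)C(C)C)C[C@H](C)OC1=O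
F7 | step 11 | (1E,3E,5S)-1-iodo-3,5-dimethylhepta-1,3-diene | CC[C@H](C)/C=C(C)/C=C/I
F8 | step 11 | (6S)-3-[(3S,4S,7E,10E,12E,14S)-9-hydroxy-4,12,14-trimethyl-5-oxo-1-(trimethylsilyl)-4-(trimethylsilyloxy)hexadeca-7,10,12-trien-1-yn-3-yl]-6-methyl-4-(triisopropylsilyloxy)-5,6-dihydro-2H-pyran-2-one (C9 epimers) | CC[C@H](C)/C=C(C)/C=C/C(O)/C=C/CC(=O)[C@@](C)(O[Si](C)(C)C)[C@H](C#C[Si](C)(C)C)C1=C(O[Si](C(C)C)(C(C)C)C(C)C)C[C@H](C)OC1=O
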